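## Structural features

The target is a flavone: benzene ring A is fused to the 4-pyranone ring C to give a 4H-chromen-4-one, and the 4-methoxyphenyl ring B is attached to C2 by a single C–C bond. Every position of rings A and C is substituted, with methoxyls at C3, C5, C6 and C8, a free hydroxyl at C7, the carbonyl at C4 and the ring oxygen O1 on C8a. There is no stereocentre, so no relative configuration between neighbouring centres has to be controlled. The fragile groups are the free 7-phenol on a penta-oxygenated ring, which is prone to oxidation, the pyranone, a vinylogous ester that hot alkali or strong nucleophiles open at C2, and the 5-methoxyl peri to the carbonyl, which Lewis acids remove readily. The real difficulty is the oxygen pattern of ring A: five contiguous oxygenated carbons, of which only the C7 oxygen must stay unmethylated. The key step exploits the latent symmetry of ring A: C4a lies para to C7, and while ring C is open the pairs C6/C8 and C5/C8a are equivalent, so that the unit C4–C4a with the C6-OMe, C7-O and C8-OMe triad is the carbon skeleton of syringic acid carrying two extra, equivalent ortho oxygens. Forming C3–C4 and then closing O1–C2 through either ortho oxygen gives the same chromenone, leaves the other ortho oxygen as the chelated C5 hydroxyl, and keeps the C7 oxygen separately masked.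

## Logic of the disconnections

15 from 14: the O–CH2 bond of a benzyl group on the C7 oxygen is cut. This oxygen must stay distinct from the four methylated ones, and a group removed by neutral hydrogenolysis lets the oxidation-prone phenol appear only at the end. The forward step must leave the C2=C3 bond and the aryl ethers untouched.

14 from 13: the O–CH3 bond at C5 is cut. In 13 this is the only free hydroxyl, so no selectivity question arises. The forward step must alkylate a hydrogen-bonded, flanked phenol without opening the pyranone.

13 from 9 and 10 (through 11 and 12): O1–C2 is cut first, then C3–C4. This separates a ring A acyl donor from a ring B ketone that already holds C2, C3 and the C3 methoxyl. Because 9 is symmetric, ring closure has no regiochemical choice. The problem is reduced from a fused bicycle to two monocyclic aromatics, one of them purchased. The forward step needs C-acylation of a lithium enolate by a di-ortho-substituted acyl chloride, and an acid treatment that removes two acetal groups but keeps the benzyl ether.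

9 from 8: the C–Cl bond is cut. The acyl chloride is made last, because the ortho acetal ethers tolerate neither strong acid nor storage next to an acyl chloride. The forward step needs a neutral chlorinating agent and immediate use of the product.

8 from 6 (through 7): the O–CH2 bonds of three methoxymethyl groups are cut. The two ortho hydroxyls need a mask that survives enolate chemistry, falls off in the acidic ring-closing medium and is orthogonal to benzyl. The carboxyl group is alkylated unavoidably as well, so the forward step must etherify two hindered hydroxyls completely and then cleave only the acylal-type ester.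

6 from 5: the two aryl C–O bonds that become O1 and the C5 oxygen are cut. An ortho-halobenzoate is a privileged substrate for copper-mediated substitution, and both positions are equivalent. The forward step must substitute twice, and the electron-rich product must survive isolation without decarboxylation.

5 from 4: two C–Br bonds are cut at the only free ring positions, each ortho to one methoxyl and para to the other. The free acid is brominated, not an ester, so that no di-ortho-brominated ester has to be hydrolysed later. The forward step needs substitution at C–H and not ipso attack at the carboxyl-bearing carbon.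

4 from 1 and 2 (through 3): the benzyl–O bond and the methyl ester C–O bond are cut. 1 already carries the C6/C7/C8 oxygen triad with the C7 oxygen uniquely free, so the differentiation the target requires comes with the starting material. The forward steps are routine.

## Other disconnections considered

Alternative 1: The cut is the C4a–C5 bond of ring A in flavone numbering. Ring A is opened to the acyclic ester A1, methyl 2,4,8-trimethoxy-3,5,7-trioxooctanoate. In the forward key step Mg(OMe)2 in methanol would chelate the polycarbonyl chain of A1, and the C6 carbanion would attack the C1 ester carbonyl in a 6-exo-trig Claisen closure. Loss of methoxide and enolisation would give the acylphloroglucinol A2, 2-methoxy-1-(2,4,6-trihydroxy-3,5-dimethoxyphenyl)ethanone.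
- In its favour: all ring A oxygens come from carbonyl groups, so no arene halogenation or copper chemistry is needed, and A2 already carries C3 with its methoxyl.
- Against it: A1 is a highly enolised, α-oxygenated poly-β-carbonyl compound with three acidic sites. Its own preparation would be longer and less certain than the path from 1 to 9. Aldol-type closure and lactonisation of the chain of A1 compete with the Claisen mode, and the α-methoxyls change the chelation on which the magnesium template relies. A2 has three free hydroxyls and no ring B. An aroylation and cyclodehydration of the Allan–Robinson type would still be needed, followed by benzylation of the 7-hydroxyl, methylation of the 5-hydroxyl and debenzylation.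
- Comparison: on structure the alternative is equal in using the symmetry of ring A, and better in that the hexasubstituted benzene ring is built and not decorated. On mechanism both plans rest on Claisen-type acylation, but the chosen plan joins two stable partners with one enolisable site. On step economy the alternative is clearly longer, because the flavone assembly only begins at A2, whereas 13 is reached with the C5/C7 differentiation in place.

Alternative 2: The cuts are C4a–C4 and C4–C3, with the carbonyl carbon supplied by carbon monoxide A5, and O1–C2. The partners are the symmetric aryl iodide A3, 1-iodo-3,5-dimethoxy-2,4,6-tris(methoxymethoxy)benzene, and the alkyne A4, 1-ethynyl-4-methoxybenzene. Forward, Pd(PPh3)2Cl2, a divalent palladium precatalyst that is reduced in the flask to zerovalent palladium, and triethylamine under A5 would effect oxidative addition of A3, insertion of A5, alkynyl transfer from A4 and reductive elimination. This would give the ynone A6, 1-[3,5-dimethoxy-2,4,6-tris(methoxymethoxy)phenyl]-3-(4-methoxyphenyl)prop-2-yn-1-one. Methanolic HCl added to the same flask would remove the acetal groups of A6, and an ortho hydroxyl would add 6-endo-dig to the triple bond to give A7, 5,7-dihydroxy-6,8-dimethoxy-2-(4-methoxyphenyl)-4H-chromen-4-one.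
- In its favour: three components are joined catalytically, A4 and A5 are cheap, A3 is symmetric like 9, and neither a strong base at low temperature nor a labile acyl chloride is needed.
- Against it: A7 has no oxygen at C3. The C3–O bond would have to be made afterwards by oxidation of the pyranone alkene or by C3 metalation and oxidation on an electron-rich polyphenol, followed by methylation. A7 has both the 5- and 7-hydroxyls free, and the 7-hydroxyl would be expected to alkylate first, the opposite of what the target needs, unless the para oxygen of A3 is benzylated from the start. Oxidative addition to the di-ortho-substituted, electron-rich A3 should be slow. Direct coupling of A3 with A4 without uptake of A5, and 5-exo-dig instead of 6-endo-dig closure of A6 once its acetal groups are lost, are competing pathways. A3 needs a synthesis of its own that is not shorter than 1 to 9.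
- Comparison: on structure the use of ring A symmetry is equal and the convergence is better, but the skeleton reached is the 3-deoxy one. On mechanism the palladium catalysis is milder, which is a point for the alternative, but it has two selectivity questions, at the formation of A6 and at its ring closure, against one (C- versus O-acylation) in the chosen plan. On step economy the key step is equal (one flask, ring C closed), but at least four further steps would follow A7, against two after 13.

Alternative 3: The cuts are C4–C4a and O1–C2. The partners are the triol A8, 2,4-dimethoxybenzene-1,3,5-triol, and the racemic ketoester A9, ethyl 2-methoxy-3-(4-methoxyphenyl)-3-oxopropanoate. Forward, neat fusion at about 250 °C would acylate the only unsubstituted ring carbon of A8 with the ester carbon of A9, probably through an acylketene formed by loss of the ester alcohol. A flanking hydroxyl would then condense with the ketone to give A10, 5,7-dihydroxy-3,6,8-trimethoxy-2-(4-methoxyphenyl)-4H-chromen-4-one.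
- In its favour: this is the shortest assembly of the full 3-methoxyflavone, one operation without reagents or protecting groups. The C3 methoxyl is in place as in the chosen plan, and A8 can react at only one carbon.
- Against it: A8 is an air-sensitive, penta-oxygenated phenol that is not a catalogue chemical and would have to be made. Fusion at 250 °C invites oxidative decomposition. α-Substituted aroylacetates such as A9 are expected to be poor partners in this condensation. The Pechmann-type orientation, in which the ring carbon of A8 attacks the ketone carbonyl of A9 instead of the ester carbon, is a competing course. A10 has both the 5- and 7-hydroxyls free, so selective benzylation of the 7-hydroxyl, methylation of the 5-hydroxyl and hydrogenolysis (three steps) would follow.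
- Comparison: on structure the two plans are equal, since A9 is 10 extended by the carbon that becomes C4, which here comes from the ring B partner. On mechanism the chosen plan is better controlled: a low-temperature enolate acylation and a separate acid closure, against an uncatalysed thermal condensation. On step economy the alternative is better for the ring-forming event, and it would be at least equal overall if A8 were available in three steps or fewer. Its weakness is that the hydroxyl differentiation is made after the ring is formed, whereas in the chosen plan it comes from 1.

Key step: step 6

Assumption: 1, 2 and 10 are treated as catalogue chemicals; the target has no stereocentre, so none has to be set.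

Design remarks:
- Atom mapping of 9 onto 13: the acyl carbon becomes C4, C1 of the arene becomes C4a, the two acetal-bearing carbons become C8a and C5, the methoxylated carbons become C8 and C6, and the benzyloxy carbon becomes C7. No correction of these structures is needed.
- The ester of 1 is hydrolysed before the ring is brominated, because a di-ortho-brominated ester is very slow to saponify.
- Alkylation of 6 with the chloromethyl ether necessarily esterifies the carboxyl group as well. The tris-alkylated 7 is therefore made on purpose and its activated ester is cleaved selectively. The cleavage is run without an alcohol cosolvent, so that 7 cannot be transesterified to a simple alkyl ester, which would resist hydrolysis between two ortho substituents.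
- 9 is generated under neutral conditions and used at once.

## Steps

Step 1
Reactants: 1 methyl syringate (methyl 4-hydroxy-3,5-dimethoxybenzoate); 2 benzyl bromide
Product: 4 4-(benzyloxy)-3,5-dimethoxybenzoic acid, via methyl ester 3 (not isolated)
Conditions: 2 (1.2 equiv), K2CO3, acetone, reflux; evaporate; then NaOH, MeOH–H2O, 60 °C; HCl to pH 2
Reagents that add atoms: sodium hydroxide, [Na+].[OH-] (supplies the carboxyl OH oxygen)
Why: Williamson etherification of the only phenol by the reactive benzylic bromide, then BAc2 saponification of the still unhindered methyl ester; the acid is freed from neutral by-products by acid–base extraction.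

Step 2
Reactants: 4 4-(benzyloxy)-3,5-dimethoxybenzoic acid
Product: 5 4-(benzyloxy)-2,6-dibromo-3,5-dimethoxybenzoic acid
Conditions: 1,3-dibromo-5,5-dimethylhydantoin (1.2 equiv), 1 M aq. NaOH, 0 °C → rt; Na2SO3; HCl to pH 2
Reagents that add atoms: 1,3-dibromo-5,5-dimethylhydantoin, CC1(C)N(Br)C(=O)N(Br)C1=O
Why: Electrophilic aromatic bromination by hypobromite formed from the N-bromo imide in aqueous base; each free position of 4 is ortho to one methoxyl and para to the other, and the carboxylate does not deactivate the ring as an ester would, so both positions should be filled while the much less activated benzyl ring is left alone.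

Step 3
Reactants: 5 4-(benzyloxy)-2,6-dibromo-3,5-dimethoxybenzoic acid
Product: 6 4-(benzyloxy)-2,6-dihydroxy-3,5-dimethoxybenzoic acid
Conditions: CuI (20 mol %), KOH (8 equiv), degassed H2O, 100 °C, argon; HCl to pH 2–3 at 0 °C, extract, concentrate below 30 °C, use directly
Reagents that add atoms: potassium hydroxide, [K+].[OH-]
Why: Copper-catalysed Ullmann-type hydroxylation of an ortho-bromobenzoate, in which the neighbouring carboxylate binds copper and directs it to each C–Br bond so that hydroxide should replace both bromines without an added ligand; the product stays as its polyanion, which resists decarboxylation, until the cold acidification.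

Step 4
Reactants: 6 4-(benzyloxy)-2,6-dihydroxy-3,5-dimethoxybenzoic acid
Product: 8 4-(benzyloxy)-3,5-dimethoxy-2,6-bis(methoxymethoxy)benzoic acid, via methoxymethyl ester 7 (not isolated)
Conditions: MOMCl (4.5 equiv), i-Pr2NEt (6 equiv), DMF, 0 °C → rt; aqueous work-up; then 2 M aq. KOH, THF, 50 °C; cold 1 M HCl to pH 4
Reagents that add atoms: chloromethyl methyl ether, COCCl; potassium hydroxide, [K+].[OH-] (supplies the carboxyl OH oxygen)
Why: Williamson-type alkylation with the reactive α-chloro ether caps the carboxylate and both phenols; the methoxymethyl ester is an activated acylal-type ester that aqueous hydroxide should cleave under conditions to which the aryl acetal ethers, the benzyl ether and the methyl ethers are inert.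

Step 5
Reactants: 8 4-(benzyloxy)-3,5-dimethoxy-2,6-bis(methoxymethoxy)benzoic acid
Product: 9 4-(benzyloxy)-3,5-dimethoxy-2,6-bis(methoxymethoxy)benzoyl chloride
Conditions: 1-chloro-N,N,2-trimethylprop-1-en-1-amine (1.0 equiv), CH2Cl2, 0 °C → rt; concentrate, use at once
Reagents that add atoms: 1-chloro-N,N,2-trimethylprop-1-en-1-amine, CC(C)=C(Cl)N(C)C
Why: The α-chloro enamine converts the acid into the acyl chloride through an acyloxyiminium chloride under neutral conditions, with an amide as the only by-product and no hydrogen chloride that would strip the acetal ethers; 9 is not stored because an ortho acetal oxygen can attack the acyl chloride.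

Step 6
Reactants: 9 4-(benzyloxy)-3,5-dimethoxy-2,6-bis(methoxymethoxy)benzoyl chloride; 10 2-methoxy-1-(4-methoxyphenyl)ethanone
Product: 13 7-(benzyloxy)-5-hydroxy-3,6,8-trimethoxy-2-(4-methoxyphenyl)-4H-chromen-4-one, via bis-MOM diketone 11 (not isolated), via dihydroxy diketone 12 (not isolated)
Conditions: 10 (2.1 equiv), LiN(SiMe3)2 (2.1 equiv), THF, −78 °C; 9 in THF, −78 → 0 °C; then HCl in MeOH (ca. 2 M), 50 °C
Reagents that add atoms: none
Why: LiN(SiMe3)2 converts 10 into its lithium enolate, whose α-carbon adds to the carbonyl of 9; loss of chloride forms the C3–C4 bond, and the second equivalent of enolate deprotonates the more acidic diketone 11, which pulls the acylation forward and shields 11 from further attack. The closest known reaction type is the acylation of ketone lithium enolates with aroyl chlorides to 1,3-diketones followed by acid cyclodehydration to flavones, the intermolecular counterpart of the Baker–Venkataraman sequence. Methanolic HCl then transfers both methoxymethyl groups to methanol to give 12, although loss of the second group and ring closure may interleave. Ring C closes by 6-exo-trig addition of one ortho hydroxyl to the protonated 4-methoxybenzoyl carbonyl (O1–C2), and the resulting 2-hydroxychromanone loses water to the conjugated pyranone, which makes the closure irreversible. No stereocentre is created, because the only sp3 centre on the way, C2 of 11 and 12, is enolisable and disappears on dehydration. The step needs C- over O-acylation, which the lithium counter-ion in THF at low temperature favours, and the excess enolate should convert any enol ester into 11 by transacylation. The two ortho hydroxyls of 12 are equivalent by symmetry, so only one chromenone can form, and addition to the ring A ketone is excluded because it would close a four-membered ring. The benzyl and methyl ethers are stable to dilute methanolic HCl at 50 °C, so the C7 oxygen stays masked while the C5 hydroxyl emerges chelated to C4=O.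

Step 7
Reactants: 13 7-(benzyloxy)-5-hydroxy-3,6,8-trimethoxy-2-(4-methoxyphenyl)-4H-chromen-4-one
Product: 14 7-(benzyloxy)-3,5,6,8-tetramethoxy-2-(4-methoxyphenyl)-4H-chromen-4-one
Conditions: Me2SO4 (3 equiv), K2CO3 (5 equiv), acetone, reflux
Reagents that add atoms: dimethyl sulfate, COS(=O)(=O)OC
Why: Williamson O-methylation of the phenoxide; 13 has a single free hydroxyl, so no selectivity question arises, and its chelation to C4=O only slows the reaction, which excess methylating agent at reflux should overcome.

Step 8
Reactants: 14 7-(benzyloxy)-3,5,6,8-tetramethoxy-2-(4-methoxyphenyl)-4H-chromen-4-one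
Product: 15 7-hydroxy-3,5,6,8-tetramethoxy-2-(4-methoxyphenyl)-4H-chromen-4-one
Conditions: H2 (1 atm), 10 % Pd/C, EtOAc–MeOH, rt
Reagents that add atoms: none
Why: Heterogeneous hydrogenolysis of the benzylic C–O bond; the tetrasubstituted, conjugated C2=C3 bond of the pyranone and the aryl methyl ethers should not be reduced at ambient pressure and temperature.

## Compound list

1 | methyl syringate (methyl 4-hydroxy-3,5-dimethoxybenzoate) | COC(=O)c1cc(OC)c(O)c(OC)c1 | starting material
2 | benzyl bromide | BrCc1ccccc1 | starting material
3 | methyl 4-(benzyloxy)-3,5-dimethoxybenzoate | COC(=O)c1cc(OC)c(OCc2ccccc2)c(OC)c1 | intermediate (not isolated)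
4 | 4-(benzyloxy)-3,5-dimethoxybenzoic acid | OC(=O)c1cc(OC)c(OCc2ccccc2)c(OC)c1 | intermediate
5 | 4-(benzyloxy)-2,6-dibromo-3,5-dimethoxybenzoic acid | OC(=O)c1c(Br)c(OC)c(OCc2ccccc2)c(OC)c1Br | intermediate
6 | 4-(benzyloxy)-2,6-dihydroxy-3,5-dimethoxybenzoic acid | OC(=O)c1c(O)c(OC)c(OCc2ccccc2)c(OC)c1O | intermediate
7 | methoxymethyl 4-(benzyloxy)-3,5-dimethoxy-2,6-bis(methoxymethoxy)benzoate | COCOC(=O)c1c(OCOC)c(OC)c(OCc2ccccc2)c(OC)c1OCOC | intermediate (not isolated)
8 | 4-(benzyloxy)-3,5-dimethoxy-2,6-bis(methoxymethoxy)benzoic acid | OC(=O)c1c(OCOC)c(OC)c(OCc2ccccc2)c(OC)c1OCOC | intermediate
9 | 4-(benzyloxy)-3,5-dimethoxy-2,6-bis(methoxymethoxy)benzoyl chloride | COCOc1c(OC)c(OCc2ccccc2)c(OC)c(OCOC)c1C(Cl)=O | intermediate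
10 | 2-methoxy-1-(4-methoxyphenyl)ethanone | COCC(=O)c1ccc(OC)cc1 | starting material
11 | 1-[4-(benzyloxy)-3,5-dimethoxy-2,6-bis(methoxymethoxy)phenyl]-2-methoxy-3-(4-methoxyphenyl)propane-1,3-dione (racemic, enolisable) | COCOc1c(OC)c(OCc2ccccc2)c(OC)c(OCOC)c1C(=O)C(OC)C(=O)c1ccc(OC)cc1 | intermediate (not isolated)
12 | 1-[4-(benzyloxy)-2,6-dihydroxy-3,5-dimethoxyphenyl]-2-methoxy-3-(4-methoxyphenyl)propane-1,3-dione (racemic, enolisable) | COc1ccc(cc1)C(=O)C(OC)C(=O)c1c(O)c(OC)c(OCc2ccccc2)c(OC)c1O | intermediate (not isolated)
13 | 7-(benzyloxy)-5-hydroxy-3,6,8-trimethoxy-2-(4-methoxyphenyl)-4H-chromen-4-one | COc1ccc(-c2oc3c(OC)c(OCc4ccccc4)c(OC)c(O)c3c(=O)c2OC)cc1 | intermediate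
14 | 7-(benzyloxy)-3,5,6,8-tetramethoxy-2-(4-methoxyphenyl)-4H-chromen-4-one | COc1ccc(-c2oc3c(OC)c(OCc4ccccc4)c(OC)c(OC)c3c(=O)c2OC)cc1 | intermediate
15 | 7-hydroxy-3,5,6,8-tetramethoxy-2-(4-methoxyphenyl)-4H-chromen-4-one | COc1ccc(-c2oc3c(OC)c(O)c(OC)c(OC)c3c(=O)c2OC)cc1 | target

## Step count and least certain steps

Total step count: 8. Longest linear sequence: 8 steps (1 to 15); 10 is purchased and enters at step 6.

Step 6 (key step). The most likely failure is at the C–C bond formation: attack at the shielded carbonyl of 9 may be slow, the enolate may be acylated on oxygen, and 9 may be lost by ring closure of an ortho acetal oxygen onto the acyl chloride before the enolate reaches it. The fallback replaces acylation by aldol addition and oxidation. It sets out from 8, which would be reduced with LiAlH4 (THF, 0 °C → reflux) to [4-(benzyloxy)-3,5-dimethoxy-2,6-bis(methoxymethoxy)phenyl]methanol F1. This would be oxidised with MnO2 (CH2Cl2, rt) to 4-(benzyloxy)-3,5-dimethoxy-2,6-bis(methoxymethoxy)benzaldehyde F2. Addition of the lithium enolate of 10 (LiN(SiMe3)2, THF, −78 °C) to F2 should give 3-[4-(benzyloxy)-3,5-dimethoxy-2,6-bis(methoxymethoxy)phenyl]-3-hydroxy-2-methoxy-1-(4-methoxyphenyl)propan-1-one F3 as a mixture of diastereomers, which is of no consequence. Dess–Martin oxidation of F3 would give 11, where the route is rejoined; 11 is then taken to 13 with methanolic HCl as in step 6.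

Step 3. The most likely failure is loss of carbon dioxide, together with air oxidation, when the penta-oxygenated acid is set free from its polyanion during acidic isolation. The fallback accepts the decarboxylation and reinstalls the carboxyl group by directed metalation. It sets out from 5, which is hydroxylated as in step 3. The acidified solution is then warmed until decarboxylation is complete, giving 5-(benzyloxy)-4,6-dimethoxybenzene-1,3-diol F4. Etherification (MOMCl, i-Pr2NEt, CH2Cl2) would give 3-(benzyloxy)-2,4-dimethoxy-1,5-bis(methoxymethoxy)benzene F5. Its only ring C–H lies between the two acetal ethers and should be lithiated selectively with n-BuLi (THF, −20 → 0 °C). Quenching with CO2 and mild acidification returns the route at 8, bypassing the isolation of 6 and the ester cleavage of 7.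

Step 2. The most likely failure is ipso attack of the electrophile at the carboxyl-bearing carbon, which is para to the benzyloxy group, with loss of carbon dioxide; a second possibility is that the second bromination stalls. The fallback brominates an ester, which cannot decarboxylate, and then cleaves it by dealkylation instead of acyl substitution. It sets out from 3, isolated by stopping step 1 before the hydrolysis. NBS (2.4 equiv, MeCN, 50 °C, dark) should give methyl 4-(benzyloxy)-2,6-dibromo-3,5-dimethoxybenzoate F6. LiI in pyridine at reflux should then remove the ester methyl group by SN2 attack, which avoids the shielded carbonyl, and acidification returns the route at 5.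

Step 5. The most likely failure is decomposition of the acyl chloride during its formation or concentration, by intramolecular attack of an ortho acetal oxygen and demethylation by chloride. The fallback uses a storable, chloride-free acyl donor. It sets out from 8, which would be coupled with 1H-benzotriazole (N,N'-dicyclohexylcarbodiimide, CH2Cl2, rt) to (1H-benzotriazol-1-yl)[4-(benzyloxy)-3,5-dimethoxy-2,6-bis(methoxymethoxy)phenyl]methanone F7. N-Acylbenzotriazoles are established C-acylating agents for ketone lithium enolates, so F7 and the lithium enolate of 10 (2.1 equiv, THF, −78 → 0 °C) should give 11, where the route is rejoined before the acid treatment of step 6.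

Step 4. The most likely failure is incomplete cleavage of the ester of 7, whose carbonyl is shielded by two ortho substituents, or incomplete etherification of the two hydrogen-bonded hydroxyls. The fallback uses an ester that is removed at its alkyl–oxygen bond, so that the shielded carbonyl is never attacked. It sets out from 6, whose carboxyl group would be alkylated selectively (allyl bromide, KHCO3, DMF, rt) to prop-2-en-1-yl 4-(benzyloxy)-2,6-dihydroxy-3,5-dimethoxybenzoate F8. Etherification (NaH, MOMCl, DMF, 0 °C) would give prop-2-en-1-yl 4-(benzyloxy)-3,5-dimethoxy-2,6-bis(methoxymethoxy)benzoate F9. Pd(PPh3)4, a zerovalent palladium complex, with morpholine (THF, rt) should then transfer the allyl group to the amine through a π-allyl complex, and mild acidification returns the route at 8.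

## Further compounds

F1 | step 6 | [4-(benzyloxy)-3,5-dimethoxy-2,6-bis(methoxymethoxy)phenyl]methanol | COCOc1c(OC)c(OCc2ccccc2)c(OC)c(OCOC)c1CO
F2 | step 6 | 4-(benzyloxy)-3,5-dimethoxy-2,6-bis(methoxymethoxy)benzaldehyde | COCOc1c(OC)c(OCc2ccccc2)c(OC)c(OCOC)c1C=O
F3 | step 6 | 3-[4-(benzyloxy)-3,5-dimethoxy-2,6-bis(methoxymethoxy)phenyl]-3-hydroxy-2-methoxy-1-(4-methoxyphenyl)propan-1-one (racemic mixture of diastereomers) | COCOc1c(OC)c(OCc2ccccc2)c(OC)c(OCOC)c1C(O)C(OC)C(=O)c1ccc(OC)cc1
F4 | step 3 | 5-(benzyloxy)-4,6-dimethoxybenzene-1,3-diol | COc1c(O)cc(O)c(OC)c1OCc1ccccc1
F5 | step 3 | 3-(benzyloxy)-2,4-dimethoxy-1,5-bis(methoxymethoxy)benzene | COCOc1cc(OCOC)c(OC)c(OCc2ccccc2)c1OC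
F6 | step 2 | methyl 4-(benzyloxy)-2,6-dibromo-3,5-dimethoxybenzoate | COC(=O)c1c(Br)c(OC)c(OCc2ccccc2)c(OC)c1Br
F7 | step 5 | (1H-benzotriazol-1-yl)[4-(benzyloxy)-3,5-dimethoxy-2,6-bis(methoxymethoxy)phenyl]methanone | COCOc1c(OC)c(OCc2ccccc2)c(OC)c(OCOC)c1C(=O)n1nnc2ccccc21
F8 | step 4 | prop-2-en-1-yl 4-(benzyloxy)-2,6-dihydroxy-3,5-dimethoxybenzoate | C=CCOC(=O)c1c(O)c(OC)c(OCc2ccccc2)c(OC)c1O
F9 | step 4 | prop-2-en-1-yl 4-(benzyloxy)-3,5-dimethoxy-2,6-bis(methoxymethoxy)benzoate | C=CCOC(=O)c1c(OCOC)c(OC)c(OCc2ccccc2)c(OC)c1OCOC
A1 | alternative 1 | methyl 2,4,8-trimethoxy-3,5,7-trioxooctanoate (mixture of stereoisomers and enol forms) | COCC(=O)CC(=O)C(OC)C(=O)C(OC)C(=O)OC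
A2 | alternative 1 | 2-methoxy-1-(2,4,6-trihydroxy-3,5-dimethoxyphenyl)ethanone | COCC(=O)c1c(O)c(OC)c(O)c(OC)c1O
A3 | alternative 2 | 1-iodo-3,5-dimethoxy-2,4,6-tris(methoxymethoxy)benzene | COCOc1c(OC)c(OCOC)c(OC)c(OCOC)c1I
A4 | alternative 2 | 1-ethynyl-4-methoxybenzene | C#Cc1ccc(OC)cc1
A5 | alternative 2 | carbon monoxide | [C-]#[O+]
A6 | alternative 2 | 1-[3,5-dimethoxy-2,4,6-tris(methoxymethoxy)phenyl]-3-(4-methoxyphenyl)prop-2-yn-1-one | COCOc1c(OC)c(OCOC)c(OC)c(OCOC)c1C(=O)C#Cc1ccc(OC)cc1
A7 | alternative 2 | 5,7-dihydroxy-6,8-dimethoxy-2-(4-methoxyphenyl)-4H-chromen-4-one | COc1ccc(-c2cc(=O)c3c(O)c(OC)c(O)c(OC)c3o2)cc1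
A8 | alternative 3 | 2,4-dimethoxybenzene-1,3,5-triol | COc1c(O)cc(O)c(OC)c1O
A9 | alternative 3 | ethyl 2-methoxy-3-(4-methoxyphenyl)-3-oxopropanoate (racemic) | CCOC(=O)C(OC)C(=O)c1ccc(OC)cc1
A10 | alternative 3 | 5,7-dihydroxy-3,6,8-trimethoxy-2-(4-methoxyphenyl)-4H-chromen-4-one | COc1ccc(-c2oc3c(OC)c(O)c(OC)c(O)c3c(=O)c2OC)cc1
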